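The route rests on disconnecting the C4–C4a bond of ring C. In the forward direction a terminal epoxide, activated by a mild Lewis acid, is opened at its CH2 carbon (C4) by ring A. This single operation closes the pyran ring, uncovers the 3-hydroxyl and transfers the preset C2 and C3 configurations into the 2,3-cis chroman. The feature exploited is the position of C4a on ring A: para to O7 and flanked by O1 and the acylated O5, so that, with O5 muted as its gallate, the O7 benzyl ether should steer the attack. The precursor is the threo (R,R) ether formed between an aryl epoxy carbinol and phloroglucinol monobenzyl ether monogallate.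

Key step: step 6

Remark: flavan numbering (O1, C2, C3, C4, C4a, C5 to C8, C8a) is used for the open-chain compounds too; because each of the two ring A carbons ortho to O1 is ortho or para to all three oxygens, the preference for C4a in step 6 is taken to be moderate, not absolute, and chromatographic removal of the isomeric 7-gallate is assumed.

Step 1
Reactants: 1 phloroglucinol (benzene-1,3,5-triol)
Product: 2 5-(benzyloxy)benzene-1,3-diol
Conditions: 1 (3 equiv), BnBr (1 equiv), K2CO3 (1 equiv), DMF, rt
Reagents that add atoms: benzyl bromide, BrCc1ccccc1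
Why: Williamson ether synthesis under statistical control, in which a threefold excess of the cheap, water-soluble triol and a weak base in DMF should hold the reaction at O-monobenzylation, the surplus triol being washed out with water.

Step 2
Reactants: 2 5-(benzyloxy)benzene-1,3-diol; 3 3,4,5-tris(benzyloxy)benzoic acid
Product: 4 3-(benzyloxy)-5-hydroxyphenyl 3,4,5-tris(benzyloxy)benzoate
Conditions: 2 (2.5 equiv), 3 (1 equiv), DCC (1.05 equiv), DMAP (0.1 equiv), CH2Cl2/THF, 0 °C to rt
Reagents that add atoms: none
Why: Steglich esterification, in which the symmetrical diol is taken in excess over the acid so that monoacylation prevails, the two hydroxyls being equivalent so that only one monoester can form and the surplus diol being recovered.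

Step 3
Reactants: 5 3,4,5-tris(benzyloxy)benzaldehyde
Product: 6 rac-1-[3,4,5-tris(benzyloxy)phenyl]prop-2-en-1-ol
Conditions: vinylmagnesium bromide (1.2 equiv), THF, −78 to 0 °C; aqueous quench
Reagents that add atoms: vinylmagnesium bromide, C=C[Mg]Br
Why: Grignard 1,2-addition to a non-enolisable aromatic aldehyde, which creates the future C2 as a racemate that the next step resolves.

Step 4
Reactants: 6 rac-1-[3,4,5-tris(benzyloxy)phenyl]prop-2-en-1-ol
Product: 7 (S)-[(2R)-oxiran-2-yl][3,4,5-tris(benzyloxy)phenyl]methanol (erythro epoxy alcohol)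
Conditions: Ti(OiPr)4 (0.15 equiv), L-(+)-DIPT (0.2 equiv), anhydrous t-BuOOH (0.45 equiv), 4 Å MS, CH2Cl2, −20 °C
Reagents that add atoms: tert-butyl hydroperoxide, CC(C)(C)OO
Why: Sharpless kinetic resolution by asymmetric epoxidation, in which the catalyst formed from Ti(OiPr)4 and L-(+)-DIPT should epoxidise the (R)-alcohol far faster than the (S)-alcohol and deliver oxygen to the alkene face that gives the erythro product, so that C3 (R) is set by the tartrate and C2 by selection of the enantiomer (its descriptor changes from R to S only because the oxirane carbon outranks the aryl group), while substoichiometric peroxide keeps conversion below one half and protects the enantiomeric purity.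

Step 5
Reactants: 7 (S)-[(2R)-oxiran-2-yl][3,4,5-tris(benzyloxy)phenyl]methanol; 4 3-(benzyloxy)-5-hydroxyphenyl 3,4,5-tris(benzyloxy)benzoate
Product: 8 3-(benzyloxy)-5-{(R)-[(2R)-oxiran-2-yl][3,4,5-tris(benzyloxy)phenyl]methoxy}phenyl 3,4,5-tris(benzyloxy)benzoate (threo ether)
Conditions: PPh3 (1.5 equiv), DIAD (1.5 equiv, added last), toluene, 0 °C to rt
Reagents that add atoms: none
Why: Mitsunobu etherification, an SN2 displacement of the oxyphosphonium group by the phenol with inversion at benzylic C2 that turns the erythro alcohol into the threo (R,R) ether, ionisation being disfavoured by the non-polar solvent and by the inductive pull of the oxirane and of the two meta benzyloxy groups, while oxirane and aryl ester are inert to the neutral reagents.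

Step 6
Reactants: 8 3-(benzyloxy)-5-{(R)-[(2R)-oxiran-2-yl][3,4,5-tris(benzyloxy)phenyl]methoxy}phenyl 3,4,5-tris(benzyloxy)benzoate
Product: 9 (2R,3R)-7-(benzyloxy)-3-hydroxy-2-[3,4,5-tris(benzyloxy)phenyl]chroman-5-yl 3,4,5-tris(benzyloxy)benzoate (2,3-cis)
Conditions: AuCl3 (5 mol%), AgOTf (15 mol%), 4 Å MS, ClCH2CH2Cl (0.01 M), 0 °C to rt
Reagents that add atoms: none
Why: Trivalent gold, made more electrophilic by chloride abstraction with AgOTf, binds the oxirane oxygen, and the ring A carbon that lies between O1 and the acylated O5 and para to O7 attacks the primary carbon C4 from the rear in an SN2-like Friedel–Crafts alkylation; loss of the arenium proton then restores ring A and protonates the 3-alkoxide. The closest known reaction type is the gold- or fluoroalcohol-promoted cycloalkylation of aryl 2,3-epoxypropyl ethers to chroman-3-ols. Ring C closes in the 6-endo-tet mode, because the 5-exo alternative would demand attack at the hindered secondary carbon C3 through a strained dihydrobenzofuran-like transition state. No stereocentre is formed: the C2–O1 and C3–O bonds are not touched, so the threo (2R,3R) ether is carried over into the 2,3-cis chromanol. The step needs site selectivity between the two carbons ortho to O1, and since both are ortho or para to all three oxygens it rests on the stronger para than ortho activation by the O7 benzyl ether once O5 is muted by acylation, the effect that also sends halogenation of 3-alkoxyphenyl esters para to the ether. It also needs chemoselectivity for the oxirane over the benzylic C2–O1 bond, which low catalyst loading, high dilution and low temperature are meant to secure.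

Step 7
Reactants: 9 (2R,3R)-7-(benzyloxy)-3-hydroxy-2-[3,4,5-tris(benzyloxy)phenyl]chroman-5-yl 3,4,5-tris(benzyloxy)benzoate; 3 3,4,5-tris(benzyloxy)benzoic acid
Product: 10 (2R,3R)-7-(benzyloxy)-2-[3,4,5-tris(benzyloxy)phenyl]chroman-3,5-diyl bis[3,4,5-tris(benzyloxy)benzoate]
Conditions: 3 (1.5 equiv), DCC (1.5 equiv), DMAP (0.3 equiv), CH2Cl2, rt
Reagents that add atoms: none
Why: Steglich esterification of the secondary 3-hydroxyl with retention at C3, made fail-safe by the identity of the two acyl groups, since a base-induced shift of the gallate from O5 to O3 would free a phenol that is acylated by the same acid and so leads to the same product.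

Step 8
Reactants: 10 (2R,3R)-7-(benzyloxy)-2-[3,4,5-tris(benzyloxy)phenyl]chroman-3,5-diyl bis[3,4,5-tris(benzyloxy)benzoate]
Product: 11 epigallocatechin 3,5-digallate, (2R,3R)-7-hydroxy-2-(3,4,5-trihydroxyphenyl)chroman-3,5-diyl bis(3,4,5-trihydroxybenzoate)
Conditions: H2 (1 atm), Pd(OH)2/C, THF/MeOH 4:1, rt; filtration under argon
Reagents that add atoms: none
Why: Catalytic hydrogenolysis of all ten benzyl ethers under neutral conditions, which is standard for benzylated catechin gallates and should spare both esters, the cyclic C2–O1 bond and the two stereocentres, air being excluded during filtration because the pyrogallol rings oxidise readily.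

Compound list
1 | phloroglucinol (benzene-1,3,5-triol) | Oc1cc(O)cc(O)c1 | starting material
2 | 5-(benzyloxy)benzene-1,3-diol | Oc1cc(O)cc(OCc2ccccc2)c1 | intermediate
3 | 3,4,5-tris(benzyloxy)benzoic acid | O=C(O)c1cc(OCc2ccccc2)c(OCc2ccccc2)c(OCc2ccccc2)c1 | starting material
4 | 3-(benzyloxy)-5-hydroxyphenyl 3,4,5-tris(benzyloxy)benzoate | Oc1cc(OCc2ccccc2)cc(OC(=O)c2cc(OCc3ccccc3)c(OCc3ccccc3)c(OCc3ccccc3)c2)c1 | intermediate
5 | 3,4,5-tris(benzyloxy)benzaldehyde | O=Cc1cc(OCc2ccccc2)c(OCc2ccccc2)c(OCc2ccccc2)c1 | starting material
6 | rac-1-[3,4,5-tris(benzyloxy)phenyl]prop-2-en-1-ol | C=CC(O)c1cc(OCc2ccccc2)c(OCc2ccccc2)c(OCc2ccccc2)c1 | intermediate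
7 | (S)-[(2R)-oxiran-2-yl][3,4,5-tris(benzyloxy)phenyl]methanol (erythro) | C1O[C@H]1[C@@H](O)c1cc(OCc2ccccc2)c(OCc2ccccc2)c(OCc2ccccc2)c1 | intermediate
8 | 3-(benzyloxy)-5-{(R)-[(2R)-oxiran-2-yl][3,4,5-tris(benzyloxy)phenyl]methoxy}phenyl 3,4,5-tris(benzyloxy)benzoate (threo) | C1O[C@H]1[C@H](Oc1cc(OCc2ccccc2)cc(OC(=O)c2cc(OCc3ccccc3)c(OCc3ccccc3)c(OCc3ccccc3)c2)c1)c1cc(OCc2ccccc2)c(OCc2ccccc2)c(OCc2ccccc2)c1 | intermediate
9 | (2R,3R)-7-(benzyloxy)-3-hydroxy-2-[3,4,5-tris(benzyloxy)phenyl]chroman-5-yl 3,4,5-tris(benzyloxy)benzoate | O[C@@H]1Cc2c(OC(=O)c3cc(OCc4ccccc4)c(OCc4ccccc4)c(OCc4ccccc4)c3)cc(OCc3ccccc3)cc2O[C@@H]1c1cc(OCc2ccccc2)c(OCc2ccccc2)c(OCc2ccccc2)c1 | intermediate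
10 | (2R,3R)-7-(benzyloxy)-2-[3,4,5-tris(benzyloxy)phenyl]chroman-3,5-diyl bis[3,4,5-tris(benzyloxy)benzoate] | O=C(O[C@@H]1Cc2c(OC(=O)c3cc(OCc4ccccc4)c(OCc4ccccc4)c(OCc4ccccc4)c3)cc(OCc3ccccc3)cc2O[C@@H]1c1cc(OCc2ccccc2)c(OCc2ccccc2)c(OCc2ccccc2)c1)c1cc(OCc2ccccc2)c(OCc2ccccc2)c(OCc2ccccc2)c1 | intermediate
11 | epigallocatechin 3,5-digallate, (2R,3R) | O=C(Oc1cc(O)cc2c1C[C@@H](OC(=O)c1cc(O)c(O)c(O)c1)[C@@H](c1cc(O)c(O)c(O)c1)O2)c1cc(O)c(O)c(O)c1 | target

Total step count: 8. Longest linear sequence: 6 steps (from 5 through steps 3 to 8; the branch from 1 through steps 1, 2 and 5 to 8 is equally long).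

Steps most likely to fail

1. Step 6.
- What may go wrong: the attack of ring A may divide between C4a and the carbon between O1 and O7 (poor site selectivity). The acid may also ionise the benzylic C2–O1 bond, with loss of the aryl ether and scrambling of C2.
- Fallback: the same bond would be made under neutral, reductive conditions from an aryl iodide that marks C4a in advance. It sets out from 2. Iodination with I2 and NaHCO3 in aqueous THF at 0 °C, the conditions that convert resorcinol into its 2-iodide, should place iodine between the two equivalent hydroxyls and give 5-(benzyloxy)-2-iodobenzene-1,3-diol F1. Steglich monoacylation with 3 then gives 5-(benzyloxy)-3-hydroxy-2-iodophenyl 3,4,5-tris(benzyloxy)benzoate F2. Mitsunobu coupling with 7 gives 5-(benzyloxy)-2-iodo-3-{(R)-[(2R)-oxiran-2-yl][3,4,5-tris(benzyloxy)phenyl]methoxy}phenyl 3,4,5-tris(benzyloxy)benzoate F3. A nickel-catalysed cross-electrophile coupling of aryl iodide and epoxide follows (NiCl2(dme), 2,2′-bipyridine, NaI, Et3N·HCl, Zn, DMPU, rt). In it iodide opens the oxirane at C4 and the primary alkyl iodide is joined to the aryl–nickel species, which closes ring C and comes back to the route at 9.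

2. Step 5.
- What may go wrong: the oxyphosphonium ion may ionise at benzylic C2 before the weakly nucleophilic, ester-bearing phenoxide arrives (erosion of the inversion). The phenoxide may also take over the aryl ester of a second molecule (acyl scrambling).
- Fallback: the order of events would be reversed. It sets out from 7 and an excess (3 equiv) of the ester-free, more nucleophilic diol 2. The Mitsunobu reaction should capture the oxyphosphonium ion faster and give 3-(benzyloxy)-5-{(R)-[(2R)-oxiran-2-yl][3,4,5-tris(benzyloxy)phenyl]methoxy}phenol F4. Steglich acylation of its single phenol with 3 comes back to the route at 8.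

3. Step 4.
- What may go wrong: the slow epoxidation of a monosubstituted alkene may lower the discrimination between the enantiomers, and the product of a kinetic resolution inherits every such error (insufficient enantiomeric purity).
- Fallback: the carbinol centre would be set first by catalytic asymmetric vinylation. It sets out from 5. Divinylzinc (from vinylmagnesium bromide and ZnCl2) with catalytic (+)-MIB, (2R)-3-exo-morpholinoisoborneol, in toluene at 0 °C should give (R)-1-[3,4,5-tris(benzyloxy)phenyl]prop-2-en-1-ol F5. Its matched Sharpless epoxidation with Ti(OiPr)4, L-(+)-DIPT and t-BuOOH is then run to full conversion of the (R)-alcohol. This acts as a second selection, leaves residual (S)-alcohol behind and comes back to the route at 7.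

Further compounds
F1 | step 6 | 5-(benzyloxy)-2-iodobenzene-1,3-diol | Oc1cc(OCc2ccccc2)cc(O)c1I
F2 | step 6 | 5-(benzyloxy)-3-hydroxy-2-iodophenyl 3,4,5-tris(benzyloxy)benzoate | Oc1cc(OCc2ccccc2)cc(OC(=O)c2cc(OCc3ccccc3)c(OCc3ccccc3)c(OCc3ccccc3)c2)c1I
F3 | step 6 | 5-(benzyloxy)-2-iodo-3-{(R)-[(2R)-oxiran-2-yl][3,4,5-tris(benzyloxy)phenyl]methoxy}phenyl 3,4,5-tris(benzyloxy)benzoate | C1O[C@H]1[C@H](Oc1cc(OCc2ccccc2)cc(OC(=O)c2cc(OCc3ccccc3)c(OCc3ccccc3)c(OCc3ccccc3)c2)c1I)c1cc(OCc2ccccc2)c(OCc2ccccc2)c(OCc2ccccc2)c1
F4 | step 5 | 3-(benzyloxy)-5-{(R)-[(2R)-oxiran-2-yl][3,4,5-tris(benzyloxy)phenyl]methoxy}phenol | C1O[C@H]1[C@H](Oc1cc(O)cc(OCc2ccccc2)c1)c1cc(OCc2ccccc2)c(OCc2ccccc2)c(OCc2ccccc2)c1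
F5 | step 4 | (R)-1-[3,4,5-tris(benzyloxy)phenyl]prop-2-en-1-ol | C=C[C@@H](O)c1cc(OCc2ccccc2)c(OCc2ccccc2)c(OCc2ccccc2)c1
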